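**Strategy.** Ring B is cut at C7–C8 and at the ring-fusion bond C5–C10 (eudesmane numbering), which opens ring A as well. A temporary C9 ketone makes C10 and C8 the two nucleophilic α-carbons. C5 is the secondary carbon of a C4–C5 epoxide (the future 4-carbinol) and C7 the terminus of an allylic pivalate (the future isopropenyl group). One base/palladium operation on this acyclic precursor, which already carries the 4H-flavene at C1, closes rings A and B as an α,α′-annulation and relays the epoxide configuration to C5, C10 and C7. An N-heterocyclic-carbene homoenolate addition joins C1 to C4′ beforehand; Wolff–Kishner reduction removes the C9 oxygen at the end.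

Key step: step 13

Remark: terpenoid carbons carry eudesmane numbers (C1–C15) and flavene carbons primed chromene numbers in every intermediate; compounds 16–18 are used as mixtures of C10 epimers because C10 is planarised in step 13.

Step 1
Reactants: 1 2-methyl-2-vinyloxirane (racemic)
Product: 2 (2E)-4-chloro-2-methylbut-2-en-1-ol
Conditions: TiCl4, CH2Cl2, −85 °C; aq. HCl
Reagents that add atoms: titanium tetrachloride, Cl[Ti](Cl)(Cl)Cl
Why: Lewis-acid-mediated SN2′ (conjugate) opening of the vinyl epoxide by chloride should give the E trisubstituted allylic alcohol; no stereocentre is formed.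

Step 2
Reactants: 3 hex-1-en-5-yne; 2 (2E)-4-chloro-2-methylbut-2-en-1-ol
Product: 5 (2E,5E)-2,6-dimethyldeca-2,5,9-trien-1-ol, via alkenylalane 4 (not isolated)
Conditions: AlMe3 (2 equiv), Cp2ZrCl2 (0.2 equiv), CH2Cl2, 0 °C → rt; then 2 (as its dimethylaluminium alkoxide), Pd(PPh3)4 (3 mol %), THF, rt
Reagents that add atoms: trimethylaluminium, C[Al](C)C
Why: Zirconium-catalysed syn methylalumination of the alkyne (Negishi carboalumination) should fix the E geometry of C4=C5 and deliver C15, and the palladium-catalysed allyl–alkenyl cross-coupling should join C5 to the primary allylic terminus C6 with retention of both alkene geometries.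

Step 3
Reactants: 5 (2E,5E)-2,6-dimethyldeca-2,5,9-trien-1-ol
Product: 6 (2E,5E)-2,6-dimethyldeca-2,5,9-trien-1-yl pivalate
Conditions: pivaloyl chloride, pyridine, DMAP (cat.), CH2Cl2, 0 °C
Reagents that add atoms: pivaloyl chloride, CC(C)(C)C(Cl)=O
Why: Acylation of the primary alcohol gives an ester that deactivates C7=C11 towards electrophilic oxidants and later serves as the leaving group for the π-allyl chemistry.

Step 4
Reactants: 6 (2E,5E)-2,6-dimethyldeca-2,5,9-trien-1-yl pivalate
Product: 7 (2E)-4-[(2R,3R)-3-(but-3-en-1-yl)-3-methyloxiran-2-yl]-2-methylbut-2-en-1-yl pivalate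
Conditions: D-fructose-derived Shi ketone (0.3 equiv), KHSO5 (as Oxone), K2CO3, Bu4NHSO4, MeCN/CH2(OMe)2/aq. Na2B4O7 buffer, 0 °C
Reagents that add atoms: potassium peroxymonosulfate, [K+].[O-]S(=O)(=O)OO
Why: Shi asymmetric epoxidation (chiral dioxirane, spiro transition state) should oxidise only the electron-rich trisubstituted C4=C5 alkene, since the vinyl group and the pivalate-deactivated C7=C11 alkene react far more slowly; the catalyst sets C4 and C5 as R,R.

Step 5
Reactants: 7 (2E)-4-[(2R,3R)-3-(but-3-en-1-yl)-3-methyloxiran-2-yl]-2-methylbut-2-en-1-yl pivalate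
Product: 8 (2E)-2-methyl-4-{(2R,3R)-3-methyl-3-[(3E)-5-oxopent-3-en-1-yl]oxiran-2-yl}but-2-en-1-yl pivalate
Conditions: crotonaldehyde (5 equiv), second-generation Hoveyda–Grubbs catalyst RuCl2(H2IMes)(=CH-C6H4-2-OiPr) (3 mol %), CH2Cl2, 40 °C
Reagents that add atoms: (E)-but-2-enal, C/C=C/C=O
Why: Olefin cross-metathesis of the monosubstituted alkene with an excess of the enal should give the E enal, the trisubstituted alkenes and the epoxide being inert to the ruthenium carbene.

Step 6
Reactants: 9 1,2,3,5-tetramethoxybenzene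
Product: 10 2,3,4,6-tetramethoxybenzaldehyde
Conditions: POCl3, DMF, 0 → 60 °C; aq. NaOAc
Reagents that add atoms: N,N-dimethylformamide, CN(C)C=O
Why: Vilsmeier–Haack formylation of the electron-rich arene occurs at one of its two equivalent free positions.

Step 7
Reactants: 10 2,3,4,6-tetramethoxybenzaldehyde
Product: 11 2-hydroxy-3,4,6-trimethoxybenzaldehyde
Conditions: BCl3 (1.1 equiv), CH2Cl2, −78 → 0 °C; H2O
Reagents that add atoms: none
Why: Chelation-controlled mono-demethylation ortho to the formyl group should cleave the ortho ether that is flanked on both sides (C2), which is the twisted and more basic one.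

Step 8
Reactants: 11 2-hydroxy-3,4,6-trimethoxybenzaldehyde; 12 acetophenone
Product: 13 (2E)-3-(2-hydroxy-3,4,6-trimethoxyphenyl)-1-phenylprop-2-en-1-one
Conditions: KOH, EtOH/H2O, rt; aq. HCl
Reagents that add atoms: none
Why: Claisen–Schmidt (aldol) condensation gives the E enone; the phenol travels as its phenoxide and is recovered on acidification.

Step 9
Reactants: 8 (2E)-2-methyl-4-{(2R,3R)-3-methyl-3-[(3E)-5-oxopent-3-en-1-yl]oxiran-2-yl}but-2-en-1-yl pivalate; 13 (2E)-3-(2-hydroxy-3,4,6-trimethoxyphenyl)-1-phenylprop-2-en-1-one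
Product: 14 methyl (3R,4R)-4-(2-hydroxy-3,4,6-trimethoxyphenyl)-3-{2-[(2R,3R)-2-methyl-3-((2E)-3-methyl-4-(pivaloyloxy)but-2-en-1-yl)oxiran-2-yl]ethyl}-6-oxo-6-phenylhexanoate
Conditions: aminoindanol-derived N-mesityl triazolium tetrafluoroborate (enantiomer matched to the 3R product, 10 mol %), DBU (15 mol %), THF/MeOH 5:1, rt
Reagents that add atoms: methanol, CO
Why: NHC-catalysed homoenolate conjugate addition (polarity reversal of the enal β-carbon C1 by the carbene) to the chalcone β-carbon C4′, followed by methanolysis of the acyl azolium, should give the δ-keto ester; the chiral carbene selects the face of C1 and the open Michael transition state should place the C2 chain and the aryl group syn (3R,4R).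

Step 10
Reactants: 14 methyl (3R,4R)-4-(2-hydroxy-3,4,6-trimethoxyphenyl)-3-{2-[(2R,3R)-2-methyl-3-((2E)-3-methyl-4-(pivaloyloxy)but-2-en-1-yl)oxiran-2-yl]ethyl}-6-oxo-6-phenylhexanoate
Product: 15 methyl (3R)-5-{(2R,3R)-2-methyl-3-[(2E)-3-methyl-4-(pivaloyloxy)but-2-en-1-yl]oxiran-2-yl}-3-[(4S)-5,7,8-trimethoxy-2-phenyl-4H-chromen-4-yl]pentanoate
Conditions: PPTS (10 mol %), 4 Å MS, toluene, 40 °C
Reagents that add atoms: none
Why: Acid-catalysed cyclodehydration of the δ-(2-hydroxyaryl) ketone should give the 2-phenyl-4H-chromene without touching C4′, and the weak buffered acid should spare the trisubstituted epoxide.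

Step 11
Reactants: 15 methyl (3R)-5-{(2R,3R)-2-methyl-3-[(2E)-3-methyl-4-(pivaloyloxy)but-2-en-1-yl]oxiran-2-yl}-3-[(4S)-5,7,8-trimethoxy-2-phenyl-4H-chromen-4-yl]pentanoate
Product: 16 methyl (2RS,3S)-2-methyl-5-{(2R,3R)-2-methyl-3-[(2E)-3-methyl-4-(pivaloyloxy)but-2-en-1-yl]oxiran-2-yl}-3-[(4S)-5,7,8-trimethoxy-2-phenyl-4H-chromen-4-yl]pentanoate
Conditions: LiN(iPr)2 (1.1 equiv), THF, −78 °C; MeI
Reagents that add atoms: iodomethane, CI
Why: Ester enolate alkylation installs the C14 methyl group at C10; both C10 epimers are carried on because this centre becomes an enolate carbon in step 13.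

Step 12
Reactants: 16 methyl (2RS,3S)-2-methyl-5-{(2R,3R)-2-methyl-3-[(2E)-3-methyl-4-(pivaloyloxy)but-2-en-1-yl]oxiran-2-yl}-3-[(4S)-5,7,8-trimethoxy-2-phenyl-4H-chromen-4-yl]pentanoate
Product: 18 (2E)-2-methyl-4-{(2R,3R)-3-methyl-3-[(3S,4RS)-4-methyl-5-oxo-3-((4S)-5,7,8-trimethoxy-2-phenyl-4H-chromen-4-yl)hexyl]oxiran-2-yl}but-2-en-1-yl pivalate, via Weinreb amide 17 (not isolated)
Conditions: MeNHOMe·HCl (3 equiv), i-PrMgCl (6 equiv), THF, −20 → 0 °C; then MeMgBr (3 equiv), 0 °C; aq. NH4Cl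
Reagents that add atoms: methylmagnesium bromide, C[Mg]Br; N,O-dimethylhydroxylamine hydrochloride, CNOC.Cl (its atoms stay only in 17)
Why: One-pot Weinreb ketone synthesis: the magnesium amide converts the ester into the N-methoxy-N-methylamide, which accepts only one equivalent of the Grignard reagent and so gives the methyl ketone (C8), while the hindered pivalate and the epoxide should survive at 0 °C.

Step 13
Reactants: 18 (2E)-2-methyl-4-{(2R,3R)-3-methyl-3-[(3S,4RS)-4-methyl-5-oxo-3-((4S)-5,7,8-trimethoxy-2-phenyl-4H-chromen-4-yl)hexyl]oxiran-2-yl}but-2-en-1-yl pivalate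
Product: 20 (1S,4R,5R,7S,10S)-4-hydroxy-1-[(4S)-5,7,8-trimethoxy-2-phenyl-4H-chromen-4-yl]eudesm-11-en-9-one, via ring-A hydroxy ketone 19 (not isolated)
Conditions: KN(SiMe3)2 (1.0 equiv), t-BuOH (0.1 equiv), THF (5 mM), −78 → 40 °C; then Pd(PPh3)4 (5 mol %), same flask, 50 °C
Reagents that add atoms: none
Why: Proton transfer equilibrates the kinetic methyl enolate with the tetrasubstituted C10 enolate, and only the latter can reach the epoxide: it attacks C5 anti to the C–O bond (SN2, inversion) through a chair transition state, which closes ring A in the 6-endo mode and frees the C4 alkoxide; this alkoxide is more basic than a ketone enolate and passes the charge on to C8. Zerovalent palladium then ionises the allylic pivalate and the C8 enolate attacks the π-allyl terminus C7 (6-exo), which closes ring B and turns C7=C11 into the C11=C12 isopropenyl group. The closest known reaction types are the intramolecular alkylation of ketone or nitrile anions by epoxides and the Tsuji–Trost allylation of ketone enolates; together they amount to an α,α′-annulation of the C9 ketone. C4 keeps the configuration of the epoxide and C5 is its stereospecific inverse; C10 is set by the ring-A chair in which the C1 flavenyl group and the enolate arm are equatorial and the small methyl group is axial, and C7 by the ring-B chair with the π-allyl unit equatorial. The step needs 6-endo over 5-exo opening (secured by the fully substituted C4), C- over O-allylation (secured by one equivalent of base, which leaves the tertiary alcohol protonated) and the right enolate for each event (secured by ring size, since each enolate has only one six-membered option).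

Step 14
Reactants: 20 (1S,4R,5R,7S,10S)-4-hydroxy-1-[(4S)-5,7,8-trimethoxy-2-phenyl-4H-chromen-4-yl]eudesm-11-en-9-one
Product: 22 (1S,4R,5R,7R,10S)-1-[(4S)-5,7,8-trimethoxy-2-phenyl-4H-chromen-4-yl]eudesm-11-en-4-ol (CNP0390914.1), via hydrazone 21 (not isolated)
Conditions: N2H4·H2O, KOH, diethylene glycol, 130 °C, then distillation to 200 °C
Reagents that add atoms: hydrazine hydrate, NN.O (its nitrogen atoms stay only in 21)
Why: Wolff–Kishner reduction (Huang-Minlon procedure) replaces the C9 carbonyl by CH2; the enol ether, the tertiary alcohol and the 1,1-disubstituted alkene should tolerate hot alkali, and no stereocentre is touched.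

Compound list
1 | 2-methyl-2-vinyloxirane (racemic) | C=CC1(C)CO1 | starting material
2 | (2E)-4-chloro-2-methylbut-2-en-1-ol | OC/C(C)=C/CCl | intermediate
3 | hex-1-en-5-yne | C=CCCC#C | starting material
4 | dimethyl[(1E)-2-methylhexa-1,5-dien-1-yl]alumane | C=CCC/C(C)=C/[Al](C)C | intermediate
5 | (2E,5E)-2,6-dimethyldeca-2,5,9-trien-1-ol | OC/C(C)=C/C/C=C(\C)CCC=C | intermediate
6 | (2E,5E)-2,6-dimethyldeca-2,5,9-trien-1-yl pivalate | CC(C)(C)C(=O)OC/C(C)=C/C/C=C(\C)CCC=C | intermediate
7 | (2E)-4-[(2R,3R)-3-(but-3-en-1-yl)-3-methyloxiran-2-yl]-2-methylbut-2-en-1-yl pivalate | C=CCC[C@@]1(C)O[C@@H]1C/C=C(\C)COC(=O)C(C)(C)C | intermediate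
8 | (2E)-2-methyl-4-{(2R,3R)-3-methyl-3-[(3E)-5-oxopent-3-en-1-yl]oxiran-2-yl}but-2-en-1-yl pivalate | O=C/C=C/CC[C@@]1(C)O[C@@H]1C/C=C(\C)COC(=O)C(C)(C)C | intermediate
9 | 1,2,3,5-tetramethoxybenzene | COc1cc(OC)c(OC)c(OC)c1 | starting material
10 | 2,3,4,6-tetramethoxybenzaldehyde | O=Cc1c(OC)cc(OC)c(OC)c1OC | intermediate
11 | 2-hydroxy-3,4,6-trimethoxybenzaldehyde | O=Cc1c(OC)cc(OC)c(OC)c1O | intermediate
12 | acetophenone | CC(=O)c1ccccc1 | starting material
13 | (2E)-3-(2-hydroxy-3,4,6-trimethoxyphenyl)-1-phenylprop-2-en-1-one | O=C(/C=C/c1c(O)c(OC)c(OC)cc1OC)c1ccccc1 | intermediate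
14 | methyl (3R,4R)-4-(2-hydroxy-3,4,6-trimethoxyphenyl)-3-{2-[(2R,3R)-2-methyl-3-((2E)-3-methyl-4-(pivaloyloxy)but-2-en-1-yl)oxiran-2-yl]ethyl}-6-oxo-6-phenylhexanoate | COC(=O)C[C@@H](CC[C@@]1(C)O[C@@H]1C/C=C(\C)COC(=O)C(C)(C)C)[C@@H](CC(=O)c1ccccc1)c1c(O)c(OC)c(OC)cc1OC | intermediate
15 | methyl (3R)-5-{(2R,3R)-2-methyl-3-[(2E)-3-methyl-4-(pivaloyloxy)but-2-en-1-yl]oxiran-2-yl}-3-[(4S)-5,7,8-trimethoxy-2-phenyl-4H-chromen-4-yl]pentanoate | COC(=O)C[C@@H](CC[C@@]1(C)O[C@@H]1C/C=C(\C)COC(=O)C(C)(C)C)[C@H]1C=C(c2ccccc2)Oc2c(OC)c(OC)cc(OC)c21 | intermediate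
16 | methyl (2RS,3S)-2-methyl-5-{(2R,3R)-2-methyl-3-[(2E)-3-methyl-4-(pivaloyloxy)but-2-en-1-yl]oxiran-2-yl}-3-[(4S)-5,7,8-trimethoxy-2-phenyl-4H-chromen-4-yl]pentanoate (C10 epimers) | COC(=O)C(C)[C@@H](CC[C@@]1(C)O[C@@H]1C/C=C(\C)COC(=O)C(C)(C)C)[C@H]1C=C(c2ccccc2)Oc2c(OC)c(OC)cc(OC)c21 | intermediate
17 | (2RS,3S)-N-methoxy-N,2-dimethyl-5-{(2R,3R)-2-methyl-3-[(2E)-3-methyl-4-(pivaloyloxy)but-2-en-1-yl]oxiran-2-yl}-3-[(4S)-5,7,8-trimethoxy-2-phenyl-4H-chromen-4-yl]pentanamide | CON(C)C(=O)C(C)[C@@H](CC[C@@]1(C)O[C@@H]1C/C=C(\C)COC(=O)C(C)(C)C)[C@H]1C=C(c2ccccc2)Oc2c(OC)c(OC)cc(OC)c21 | intermediate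
18 | (2E)-2-methyl-4-{(2R,3R)-3-methyl-3-[(3S,4RS)-4-methyl-5-oxo-3-((4S)-5,7,8-trimethoxy-2-phenyl-4H-chromen-4-yl)hexyl]oxiran-2-yl}but-2-en-1-yl pivalate | CC(=O)C(C)[C@@H](CC[C@@]1(C)O[C@@H]1C/C=C(\C)COC(=O)C(C)(C)C)[C@H]1C=C(c2ccccc2)Oc2c(OC)c(OC)cc(OC)c21 | intermediate
19 | ring-A hydroxy ketone: cyclohexane (C1, C2, C3, C4, C5, C10) with acetyl and methyl at C10, the (2E)-3-methyl-4-(pivaloyloxy)but-2-enyl chain at C5, methyl and hydroxyl at C4 and the (4S)-flavenyl group at C1; configuration at C1, C4, C5, C10 as in 20 | CC(=O)[C@]1(C)[C@@H](C/C=C(\C)COC(=O)C(C)(C)C)[C@](C)(O)CC[C@H]1[C@H]2C=C(c3ccccc3)Oc3c(OC)c(OC)cc(OC)c32 | intermediate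
20 | (1S,4R,5R,7S,10S)-4-hydroxy-1-[(4S)-5,7,8-trimethoxy-2-phenyl-4H-chromen-4-yl]eudesm-11-en-9-one (same spatial arrangement as the target; the label at C7 changes with the ketone) | C=C(C)[C@@H]1CC(=O)[C@]2(C)[C@@H](C1)[C@](C)(O)CC[C@H]2[C@H]1C=C(c2ccccc2)Oc2c(OC)c(OC)cc(OC)c21 | intermediate
21 | hydrazone of 20 at C9 | C=C(C)[C@@H]1CC(=NN)[C@]2(C)[C@@H](C1)[C@](C)(O)CC[C@H]2[C@H]1C=C(c2ccccc2)Oc2c(OC)c(OC)cc(OC)c21 | intermediate
22 | (1S,4R,5R,7R,10S)-1-[(4S)-5,7,8-trimethoxy-2-phenyl-4H-chromen-4-yl]eudesm-11-en-4-ol (CNP0390914.1) | C=C(C)[C@@H]1CC[C@]2(C)[C@@H](C1)[C@](C)(O)CC[C@H]2[C@H]1C=C(c2ccccc2)Oc2c(OC)c(OC)cc(OC)c21 | target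

Total step count: 14. Longest linear sequence: 11 steps (steps 1–5 and 9–14).

Steps most likely to fail

1. Step 13. The enolate may attack C5 through the chair that places its acyl arm axial (cis-fused product), the C4 alkoxide may add to the π-allyl unit instead of passing its charge to C8, or allylation may occur between molecules before ring A has closed. Fallback: from 16, crossed Claisen condensation with the lithium enolate of methyl acetate (LiN(iPr)2, THF, −78 → 0 °C) should give the β-keto ester F1. Its dianion (NaH, then n-BuLi, THF, 0 °C) opens the epoxide through the γ-carbon C10; after addition of Pd(PPh3)4 the soft, stabilised anion at C8 closes ring B by Tsuji–Trost allylation in the same flask, which should give the bicyclic β-keto ester F2. Krapcho demethoxycarbonylation (LiCl, wet DMSO, 150 °C) returns the route to 20.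

2. Step 9. Protonation of the homoenolate at C1 by methanol or by the phenol may outrun the conjugate addition (saturated ester), and the relative topicity at C1/C4′ may be poor. Fallback: from 7, cross-metathesis with methyl acrylate (second-generation Hoveyda–Grubbs catalyst) should give the enoate F3. Copper-catalysed enantioselective conjugate borylation (CuCl, NaOt-Bu, a Josiphos-type bisphosphine, B2pin2, MeOH) should give the β-boryl ester F4. Chalcone 13 is cyclised with HBF4·OEt2 in acetic acid to the flavylium salt F5. The ate complex of F4 with 3,5-bis(trifluoromethyl)phenyllithium (−78 °C) is coupled with F5 with inversion at C1 (stereospecific substitution of a boronate complex by a carbenium ion), the C4′ epimers are separated, and the route is rejoined at 15.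

3. Step 14. Hydrazone formation at the C9 carbonyl, which is flanked by the quaternary C10, may stall, and the isopropenyl double bond may migrate in hot alkali. Fallback: from 20, NaBH4 (MeOH, 0 °C) should give the C9 alcohol F6. NaH, CS2 and then MeI should convert only the secondary hydroxyl into the S-methyl xanthate F7, the tertiary C4 hydroxyl being too hindered. Barton–McCombie deoxygenation (Bu3SnH, AIBN, toluene, 110 °C) gives 22.

Further compounds
F1 | step 13 | methyl 4-methyl-3-oxo-7-{(2R,3R)-2-methyl-3-[(2E)-3-methyl-4-(pivaloyloxy)but-2-en-1-yl]oxiran-2-yl}-5-[(4S)-5,7,8-trimethoxy-2-phenyl-4H-chromen-4-yl]heptanoate (C10 epimers) | COC(=O)CC(=O)C(C)[C@@H](CC[C@@]1(C)O[C@@H]1C/C=C(\C)COC(=O)C(C)(C)C)[C@H]1C=C(c2ccccc2)Oc2c(OC)c(OC)cc(OC)c21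
F2 | step 13 | methyl 4-hydroxy-9-oxo-1-[(4S)-5,7,8-trimethoxy-2-phenyl-4H-chromen-4-yl]eudesm-11-ene-8-carboxylate (C8 epimers, other centres as in 20) | C=C(C)[C@@H]1C(C(=O)OC)C(=O)[C@]2(C)[C@@H](C1)[C@](C)(O)CC[C@H]2[C@H]1C=C(c2ccccc2)Oc2c(OC)c(OC)cc(OC)c21
F3 | step 9 | methyl (2E)-5-{(2R,3R)-2-methyl-3-[(2E)-3-methyl-4-(pivaloyloxy)but-2-en-1-yl]oxiran-2-yl}pent-2-enoate | COC(=O)/C=C/CC[C@@]1(C)O[C@@H]1C/C=C(\C)COC(=O)C(C)(C)C
F4 | step 9 | methyl (3S)-5-{(2R,3R)-2-methyl-3-[(2E)-3-methyl-4-(pivaloyloxy)but-2-en-1-yl]oxiran-2-yl}-3-(4,4,5,5-tetramethyl-1,3,2-dioxaborolan-2-yl)pentanoate | COC(=O)C[C@H](CC[C@@]1(C)O[C@@H]1C/C=C(\C)COC(=O)C(C)(C)C)B1OC(C)(C)C(C)(C)O1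
F5 | step 9 | 5,7,8-trimethoxy-2-phenylchromenylium tetrafluoroborate | COc1cc(OC)c(OC)c2[o+]c(-c3ccccc3)ccc12.F[B-](F)(F)F
F6 | step 14 | 1-[(4S)-5,7,8-trimethoxy-2-phenyl-4H-chromen-4-yl]eudesm-11-ene-4,9-diol (C9 epimers, other centres as in 20) | C=C(C)[C@@H]1CC(O)[C@]2(C)[C@@H](C1)[C@](C)(O)CC[C@H]2[C@H]1C=C(c2ccccc2)Oc2c(OC)c(OC)cc(OC)c21
F7 | step 14 | O-(C9) S-methyl xanthate of F6 | C=C(C)[C@@H]1CC(OC(=S)SC)[C@]2(C)[C@@H](C1)[C@](C)(O)CC[C@H]2[C@H]1C=C(c2ccccc2)Oc2c(OC)c(OC)cc(OC)c21
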